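Locants: flavone unit 1 = ring A (benzo), ring C (pyranone, O1–C4) and ring B (primed, OMe on C4'); flavone unit 2 = ring D (benzo, C4a''–C8a''), ring E (pyranone, O1''–C4'') and ring F (4-hydroxyphenyl); the units are joined C3'–C6''.
Enabling feature: ring D is a phloroglucinol nucleus fused to pyranone E, i.e. a folded carbonyl chain C5''–C6''–C7''–C8'' hanging from C8a'' of a 4-pyranone whose C4a'' is a vinylogous enolate carbon. C6'' can carry ring B as an sp3 α-aryl substituent before the hindered biaryl exists.
Cuts, in retrosynthetic order: three O–benzyl bonds; C4a''–C5'' (ring D, Claisen); C6''–C7'' (ester enolate acylation); C7''–C8'' (carboxylation); ring E (O1''–C8a'' cyclodehydration, C2''–C3'' diketone dianion acylation); ring C (O1–C2 oxidative closure, C2–C3 aldol condensation, C1'–C2 formylation).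
Forward order: ring C is built on the arylacetate (8), ring E is made separately and carboxylated (13), the halves are joined at C6''–C7'' (15), ring D closes last (16), and hydrogenolysis gives 17.
Stereochemistry: the target has no stereocentre; C6'' of 15 is racemic and enolisable and becomes sp2 in step 10; the E-alkene of the chalcone disappears in step 5.

Key step: step 10

Remark: the C3'–C6'' axis is treated as configurationally undefined, as in the given structure. All three phenols that must be masked are carried as benzyl ethers, so that one hydrogenolysis releases the target.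

Step 1
Reactants: 1 methyl 2-(2-methoxyphenyl)acetate
Product: 3 methyl 2-(5-formyl-2-methoxyphenyl)acetate, via chloro(methoxy)methyl arene 2 (not isolated)
Conditions: Cl2CHOMe (1.5 equiv), TiCl4 (2.2 equiv), CH2Cl2, 0 °C to rt; then ice-cold 1 M HCl
Reagents that add atoms: dichloromethyl methyl ether COC(Cl)Cl; water O
Why: Rieche formylation, in which the methoxy group directs the electrophile para to itself (the future C1'), the ortho site being more hindered, and hydrolysis of 2 on work-up should release the aldehyde while the methyl ester survives the Lewis acid.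

Step 2
Reactants: 4 2',4',6'-trihydroxyacetophenone
Product: 5 1-[2,4-bis(benzyloxy)-6-hydroxyphenyl]ethan-1-one
Conditions: BnBr (2.05 equiv), K2CO3 (2.2 equiv), DMF, 0 °C to rt
Reagents that add atoms: benzyl bromide BrCc1ccccc1
Why: Williamson ether synthesis, in which the hydroxyl that remains hydrogen-bonded to the acetyl carbonyl is the least nucleophilic, so two equivalents of bromide should stop at the dibenzyl ether with that hydroxyl free.

Step 3
Reactants: 3 methyl 2-(5-formyl-2-methoxyphenyl)acetate; 5 1-[2,4-bis(benzyloxy)-6-hydroxyphenyl]ethan-1-one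
Product: 6 (E)-2-[5-[3-[2,4-bis(benzyloxy)-6-hydroxyphenyl]-3-oxoprop-1-en-1-yl]-2-methoxyphenyl]acetic acid
Conditions: KOH (50% aq., 10 equiv), EtOH, rt, 48 h; then 2 M HCl to pH 2 at 0 °C
Reagents that add atoms: potassium hydroxide [K+].[OH-]
Why: Claisen–Schmidt condensation, in which the acetophenone enolate adds to the non-enolisable aldehyde and E1cB dehydration gives the thermodynamically preferred E-enone, while early saponification of the methyl ester turns the arylacetate into a carboxylate that cannot compete as an enolate.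

Step 4
Reactants: 6 (E)-2-[5-[3-[2,4-bis(benzyloxy)-6-hydroxyphenyl]-3-oxoprop-1-en-1-yl]-2-methoxyphenyl]acetic acid
Product: 7 methyl (E)-2-[5-[3-[2,4-bis(benzyloxy)-6-hydroxyphenyl]-3-oxoprop-1-en-1-yl]-2-methoxyphenyl]acetate
Conditions: MeI (1.5 equiv), KHCO3 (1.5 equiv), DMF, rt
Reagents that add atoms: iodomethane CI
Why: SN2 O-alkylation of a carboxylate, in which hydrogencarbonate deprotonates only the carboxylic acid, so the chelated phenol needed for ring closure should stay unmethylated.

Step 5
Reactants: 7 methyl (E)-2-[5-[3-[2,4-bis(benzyloxy)-6-hydroxyphenyl]-3-oxoprop-1-en-1-yl]-2-methoxyphenyl]acetate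
Product: 8 methyl 2-[5-[5,7-bis(benzyloxy)-4-oxo-4H-chromen-2-yl]-2-methoxyphenyl]acetate
Conditions: I2 (0.1 equiv), DMSO, 120 °C
Reagents that add atoms: none
Why: iodine/DMSO oxidative cyclisation of a 2'-hydroxychalcone, in which oxa-Michael closure of ring C is followed by α-iodination and loss of HI, DMSO reoxidising the iodide, and benzyl ethers and the ester should tolerate the conditions.

Step 6
Reactants: 9 pentane-2,4-dione; 10 methyl 4-(benzyloxy)benzoate
Product: 11 1-[4-(benzyloxy)phenyl]hexane-1,3,5-trione
Conditions: 9 (2.2 equiv), LiN(iPr)2 (4.4 equiv), THF, 0 °C; then 10 (1 equiv), 0 °C to rt; then cold 1 M HCl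
Reagents that add atoms: none
Why: Claisen acylation of a β-diketone 1,3-dianion at its terminal, more basic carbon (forming C2''–C3''), the excess dianion absorbing the acidic proton of the triketone so that the ester is consumed once.

Step 7
Reactants: 11 1-[4-(benzyloxy)phenyl]hexane-1,3,5-trione
Product: 12 2-[4-(benzyloxy)phenyl]-6-methyl-4H-pyran-4-one
Conditions: p-TsOH·H2O (0.2 equiv), toluene, reflux, Dean–Stark trap
Reagents that add atoms: none
Why: acid-catalysed cyclodehydration of a 1,3,5-triketone, in which the enol oxygen of one terminal carbonyl adds to the other and water is lost, both directions giving the same pyranone (ring E), and the benzyl aryl ether should tolerate catalytic sulfonic acid.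

Step 8
Reactants: 12 2-[4-(benzyloxy)phenyl]-6-methyl-4H-pyran-4-one
Product: 13 2-[6-[4-(benzyloxy)phenyl]-4-oxo-4H-pyran-2-yl]acetic acid
Conditions: LiN(SiMe3)2 (1.2 equiv), THF, −78 °C; then CO2 (excess), −78 °C; then 1 M HCl at 0 °C; crude acid kept cold and used at once
Reagents that add atoms: carbon dioxide O=C=O
Why: lateral (vinylogous) deprotonation of the 2-methyl group of a 4-pyranone gives a dienolate that should be carboxylated at the exocyclic carbon (forming C7''–C8''), the ring protons being too weakly acidic for the silylamide.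

Step 9
Reactants: 13 2-[6-[4-(benzyloxy)phenyl]-4-oxo-4H-pyran-2-yl]acetic acid; 8 methyl 2-[5-[5,7-bis(benzyloxy)-4-oxo-4H-chromen-2-yl]-2-methoxyphenyl]acetate
Product: 15 methyl 2-[5-[5,7-bis(benzyloxy)-4-oxo-4H-chromen-2-yl]-2-methoxyphenyl]-4-[6-[4-(benzyloxy)phenyl]-4-oxo-4H-pyran-2-yl]-3-oxobutanoate, via acyl imidazolide 14 (not isolated)
Conditions: 13 (1.3 equiv), CDI (1.25 equiv), THF, 0 °C to rt; separately 8 (1 equiv), LiN(SiMe3)2 (2.2 equiv), THF, −78 °C; imidazolide solution added at −78 °C, then −40 °C; AcOH quench at −78 °C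
Reagents that add atoms: none
Why: crossed Claisen condensation (C-acylation of a lithium ester enolate by an acyl imidazolide, forming C6''–C7''), the second equivalent of base taking up the more acidic proton of the product and the low temperature favouring acylation over proton transfer from the acidic methylene of 14.

Step 10
Reactants: 15 methyl 2-[5-[5,7-bis(benzyloxy)-4-oxo-4H-chromen-2-yl]-2-methoxyphenyl]-4-[6-[4-(benzyloxy)phenyl]-4-oxo-4H-pyran-2-yl]-3-oxobutanoate
Product: 16 6-[5-[5,7-bis(benzyloxy)-4-oxo-4H-chromen-2-yl]-2-methoxyphenyl]-2-[4-(benzyloxy)phenyl]-5,7-dihydroxy-4H-chromen-4-one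
Conditions: Mg(OMe)2 (6 equiv), MeOH/THF, reflux; then cold 1 M HCl
Reagents that add atoms: none
Why: Mg(OMe)2 in methanol converts 15 into magnesium enolates that interconvert by proton transfer, and the one deprotonated at C8'' is a dienolate of the C7'' ketone whose γ-carbon C4a'' (also the α-carbon of the pyranone carbonyl C4'') adds to the magnesium-coordinated ester carbon C5''; loss of methoxide and enolisation at C6'' and C4a'' then give ring D as an aromatic magnesium phenoxide, which makes the sequence irreversible. The closest known reaction type is the biomimetic Claisen cyclisation of poly-β-keto esters and of pyranone-masked polyketide chains to acylphloroglucinols, applied here to a chain that carries an aryl group on C6''. Ring D closes in a 6-(enolendo)-exo-trig mode through the new C4a''–C5'' bond. No stereocentre is created, and the racemic centre C6'' becomes sp2. The step needs C-acylation at C4a'' to outrun methoxide-induced retro-Claisen cleavage at C7'' and opening of ring E; the chelated C6'' enolate (the resting state) shields C7'', and the closed pyranone holds C8'' and C4'' trans across C8a''=C4a'', so the competing aldol closure of C6'' onto C4'' is geometrically impossible. Because O1'' stays bound to C8a'', only the 6''-aryl chromone can form, and the hindered C3'–C6'' bond is never made by coupling.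

Step 11
Reactants: 16 6-[5-[5,7-bis(benzyloxy)-4-oxo-4H-chromen-2-yl]-2-methoxyphenyl]-2-[4-(benzyloxy)phenyl]-5,7-dihydroxy-4H-chromen-4-one
Product: 17 6-[5-(5,7-dihydroxy-4-oxo-4H-chromen-2-yl)-2-methoxyphenyl]-5,7-dihydroxy-2-(4-hydroxyphenyl)-4H-chromen-4-one
Conditions: H2 (1 atm), 10% Pd/C, THF/MeOH, rt
Reagents that add atoms: none
Why: hydrogenolysis of three benzyl aryl ethers, in which the aryl methyl ether is inert and the C2=C3 bonds of both chromones, being vinylogous esters, should not be reduced at atmospheric pressure and room temperature.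

Compound list
1 | methyl 2-(2-methoxyphenyl)acetate | COC(=O)Cc1ccccc1OC | starting material
2 | methyl 2-[5-[chloro(methoxy)methyl]-2-methoxyphenyl]acetate (racemic, formed in the flask in step 1) | COC(=O)Cc1cc(C(Cl)OC)ccc1OC | intermediate
3 | methyl 2-(5-formyl-2-methoxyphenyl)acetate | COC(=O)Cc1cc(C=O)ccc1OC | intermediate
4 | 2',4',6'-trihydroxyacetophenone | CC(=O)c1c(O)cc(O)cc1O | starting material
5 | 1-[2,4-bis(benzyloxy)-6-hydroxyphenyl]ethan-1-one | CC(=O)c1c(O)cc(OCc2ccccc2)cc1OCc1ccccc1 | intermediate
6 | (E)-2-[5-[3-[2,4-bis(benzyloxy)-6-hydroxyphenyl]-3-oxoprop-1-en-1-yl]-2-methoxyphenyl]acetic acid | COc1ccc(/C=C/C(=O)c2c(O)cc(OCc3ccccc3)cc2OCc2ccccc2)cc1CC(=O)O | intermediate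
7 | methyl (E)-2-[5-[3-[2,4-bis(benzyloxy)-6-hydroxyphenyl]-3-oxoprop-1-en-1-yl]-2-methoxyphenyl]acetate | COc1ccc(/C=C/C(=O)c2c(O)cc(OCc3ccccc3)cc2OCc2ccccc2)cc1CC(=O)OC | intermediate
8 | methyl 2-[5-[5,7-bis(benzyloxy)-4-oxo-4H-chromen-2-yl]-2-methoxyphenyl]acetate | COC(=O)Cc1cc(-c2cc(=O)c3c(OCc4ccccc4)cc(OCc4ccccc4)cc3o2)ccc1OC | intermediate
9 | pentane-2,4-dione (acetylacetone) | CC(=O)CC(C)=O | starting material
10 | methyl 4-(benzyloxy)benzoate | COC(=O)c1ccc(OCc2ccccc2)cc1 | starting material
11 | 1-[4-(benzyloxy)phenyl]hexane-1,3,5-trione (enol tautomers) | CC(=O)CC(=O)CC(=O)c1ccc(OCc2ccccc2)cc1 | intermediate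
12 | 2-[4-(benzyloxy)phenyl]-6-methyl-4H-pyran-4-one | Cc1cc(=O)cc(-c2ccc(OCc3ccccc3)cc2)o1 | intermediate
13 | 2-[6-[4-(benzyloxy)phenyl]-4-oxo-4H-pyran-2-yl]acetic acid | OC(=O)Cc1cc(=O)cc(-c2ccc(OCc3ccccc3)cc2)o1 | intermediate
14 | 1-[[6-[4-(benzyloxy)phenyl]-4-oxo-4H-pyran-2-yl]acetyl]-1H-imidazole (formed in the flask in step 9) | O=C(Cc1cc(=O)cc(-c2ccc(OCc3ccccc3)cc2)o1)n1ccnc1 | intermediate
15 | methyl 2-[5-[5,7-bis(benzyloxy)-4-oxo-4H-chromen-2-yl]-2-methoxyphenyl]-4-[6-[4-(benzyloxy)phenyl]-4-oxo-4H-pyran-2-yl]-3-oxobutanoate (racemic at C6'', enolisable) | COC(=O)C(C(=O)Cc1cc(=O)cc(-c2ccc(OCc3ccccc3)cc2)o1)c1cc(-c2cc(=O)c3c(OCc4ccccc4)cc(OCc4ccccc4)cc3o2)ccc1OC | intermediate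
16 | 6-[5-[5,7-bis(benzyloxy)-4-oxo-4H-chromen-2-yl]-2-methoxyphenyl]-2-[4-(benzyloxy)phenyl]-5,7-dihydroxy-4H-chromen-4-one | COc1ccc(-c2cc(=O)c3c(OCc4ccccc4)cc(OCc4ccccc4)cc3o2)cc1-c1c(O)cc2oc(-c3ccc(OCc4ccccc4)cc3)cc(=O)c2c1O | intermediate
17 | 6-[5-(5,7-dihydroxy-4-oxo-4H-chromen-2-yl)-2-methoxyphenyl]-5,7-dihydroxy-2-(4-hydroxyphenyl)-4H-chromen-4-one | COc1ccc(-c2cc(=O)c3c(O)cc(O)cc3o2)cc1-c1c(O)cc2oc(-c3ccc(O)cc3)cc(=O)c2c1O | target

Total step count: 11. Longest linear sequence: 7 steps (steps 1, 3, 4, 5, 9, 10, 11); steps 2 and 6–8 are side branches.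

Steps most likely to fail

Step 10. The ring closure may lose out to retro-Claisen cleavage at C7'' or to opening of ring E by methoxide, or the chelated C6'' enolate may be too unreactive an electrophile. The fallback is a base-free thermal closure of the same bond. It sets out from 15, which is heated in o-dichlorobenzene at about 180 °C so that methanol is expelled and the α-oxoketene F1 forms. The C7''=C8'' enol tautomer of this ketene is a dienylketene that should close C4a''–C5'' by 6π-electrocyclisation and tautomerise to the phenol, so the fallback comes back to the route at 16.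

Step 9. Proton transfer from the acidic methylene of the imidazolide to the ester enolate may quench both partners before C-acylation occurs. The fallback replaces the basic enolate by a soft magnesium malonate in a decarboxylative Claisen acylation of the Masamune–Brooks type. It sets out from 8, whose lithium enolate (LiN(SiMe3)2, THF, −78 °C) is carboxylated with CO2 to the malonic half-ester F2, which is kept cold. F2 is then treated with MgCl2 and Et3N in MeCN/THF and acylated at rt by imidazolide 14, made as before from 13. Loss of CO2 on acidic work-up returns the route at 15.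

Step 8. The vinylogous β-keto acid may decarboxylate back to 12 during acidification or activation. The fallback avoids the free acid. It sets out from 12, whose lateral anion (LiN(SiMe3)2, 2.2 equiv, THF, −78 °C) is trapped with diphenyl carbonate to give the phenyl ester F3. F3 is then used directly as the acyl donor towards the lithium enolate of 8 under the conditions of step 9, so the fallback comes back to the route at 15 and bypasses 13 and 14.

Further compounds
F1 | step 10 | 2-[5-[5,7-bis(benzyloxy)-4-oxo-4H-chromen-2-yl]-2-methoxyphenyl]-4-[6-[4-(benzyloxy)phenyl]-4-oxo-4H-pyran-2-yl]buta-1-ene-1,3-dione (α-oxoketene) | O=C=C(C(=O)Cc1cc(=O)cc(-c2ccc(OCc3ccccc3)cc2)o1)c1cc(-c2cc(=O)c3c(OCc4ccccc4)cc(OCc4ccccc4)cc3o2)ccc1OC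
F2 | step 9 | 2-[5-[5,7-bis(benzyloxy)-4-oxo-4H-chromen-2-yl]-2-methoxyphenyl]-3-methoxy-3-oxopropanoic acid (racemic) | COC(=O)C(C(=O)O)c1cc(-c2cc(=O)c3c(OCc4ccccc4)cc(OCc4ccccc4)cc3o2)ccc1OC
F3 | step 8 | phenyl 2-[6-[4-(benzyloxy)phenyl]-4-oxo-4H-pyran-2-yl]acetate | O=C(Cc1cc(=O)cc(-c2ccc(OCc3ccccc3)cc2)o1)Oc1ccccc1
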